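| flask | D | X | G | temperature | remark | time |
|---|---|---|---|---|---|---|
| teal | 0.13 M | 0.195 M | 0.065 M | −15 °C | run made earlier |  |
| amber | 0.087 M | 0.195 M | 0.065 M | 0 °C | run made earlier |  |
| violet | 0.20 M | 0.195 M | 0.065 M | −15 °C | run made earlier |  |
| red | 0.13 M | 0.195 M | 0.13 M | 0 °C | run made earlier |  |
| Saturday's | 0.13 M (fed, over 8.0 h) | 0.195 M | 0.0650 M | 0 °C | all else is in the flask from the start; the feed brings no volume worth counting | 10 h |
| Thursday's | 0.13 M (fed, over 50 min) | 0.195 M | 0.0650 M | 0 °C | all else is in the flask from the start; the feed brings no volume worth counting | 10 h |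
| Wednesday's | 0.13 M | 0.195 M (fed, over 8.0 h) | 0.0650 M |  | the addition at −30 °C, then warmed to 0 °C; the feed brings no volume worth counting | 10 h |
| Friday's | 0.13 M | 0.195 M (in portions, 5, over 8.0 h) | 0.0650 M | 0 °C | first portion at the start, last at 8.0 h | 10 h |
| Tuesday's | 0.13 M | 0.195 M (fed, over 8.0 h) | 0.0650 M | 0 °C | all else is in the flask from the start; the feed brings no volume worth counting | 10 h |

- teal (time / h: L / %, E / %): 2.00: 48.4, 26.2; 3.00: 52.9, 26.4; 6.00: 57.5, 25.6; 10.0: 59.3, 24.9; 20.0: 59.4, 23.2
- amber (time / h: L / %, E / %): 2.00: 65.6, 24.1; 4.00: 66.9, 21.3; 6.00: 67.0, 19.8; 8.00: 68.0, 18.6; 10.0: 68.6, 16.8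
- violet (time / h: L / %, E / %): 4.00: 56.7, 11.6; 8.00: 59.7, 10.9; 12.0: 61.2, 11.3; 15.0: 60.1, 11.9; 20.0: 60.6, 10.9
- red (time / h: L / %, E / %): 2.00: 68.3, 12.6; 4.00: 69.3, 11.0; 6.00: 68.4, 10.4; 8.00: 67.9, 9.9; 10.0: 68.1, 9.5

(standard deviation of a reading: 0.5 percentage points)

- percent here means D units held: one Q counts as two
- what is said of L includes Q
- on the list of suspects stand: D + X <-> G + L; L + X <-> G + E; E + X <-> G + Z; D + L <-> Q; 2 X -> J
- in an amount of L, one Q counts as one L

- the flask with the highest share of L in L plus E ("all alike" if they lie within 1.5 percentage points) (Saturday's / Thursday's / Wednesday's / Friday's / Tuesday's / all alike)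
- share of L in L plus E at the end, Saturday's
- share of L in L plus E at the end, Thursday's
- share of L in L plus E at the end, Wednesday's
- share of L in L plus E at the end, Friday's
- share of L in L plus E at the end, Tuesday's

Saturday's flask makes X wait for D over 8.0 h, Thursday's over 50 min, and I set those waits against the lifetime of X towards J. I read that lifetime from the amber run, where L goes from 65.6% to 68.6% while E falls from 24.1% to 16.8%. I take c(E)/c(L) as proportional to c(X)/c(G), I count exchanges as L plus twice E, and I assume that no X has gone to J by the first reading.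

At 2.00 h: c(E)/c(L) = 0.367, exchanges 0.0990 M, c(X) = 0.0960 M, proportion 0.628

At 10.0 h: c(E)/c(L) = 0.245, exchanges 0.0889 M, c(X) = 0.0601 M

X missing: 0.0460 M

Loss constant, X missing over the product of both c(X) and the time between: 0.998 /M/h

This is a rough reading, with the scatter of its readings in it. The lifetime of X standing at its whole charge, 5.14 h, is my carried quantity.

Saturday's: wait over lifetime = 1.56, so my ceiling is 60.9% of X to J, reckoned as if D took none of X during that wait.

Thursday's: wait over lifetime = 0.162

X lost to J makes no E, so I rank Saturday's first, then Thursday's. Wednesday's, Friday's and Tuesday's give X to D by feed or in portions, and I rank them behind Thursday's.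

The forecast names Saturday's and gives 89% for Saturday's, 86% for Thursday's, 80.5% for Wednesday's, 82.5% for Friday's and 82% for Tuesday's: “Exchange settles within about 2 h at 0 °C, so the end share depends mainly on how much X survives.”

The flasks give 91.3% for Saturday's, 86.5% for Thursday's, 82.7% for Wednesday's, 82.9% for Friday's and 83.1% for Tuesday's.

    D + X ⇌ G + L (K = 23.0, k = 47.0 /M/h, Ea = 54.0 kJ/mol, ΔH = −21.0 kJ/mol)
    L + X ⇌ G + E (K = 0.820, k = 71.0 /M/h, Ea = 41.0 kJ/mol, ΔH = −45.0 kJ/mol)
    E + X ⇌ G + Z (K = 0.190, k = 130 /M/h, Ea = 50.0 kJ/mol, ΔH = 0 kJ/mol)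
    D + L ⇌ Q, settled at all times (K = 9.30 /M, ΔH = −25.0 kJ/mol)
    2 X → J (k = 0.530 /M/h, Ea = 49.0 kJ/mol)
    (constants at 0 °C)

Saturday's holds J 0.0341 M at 8.00 h, which took 35.0% of X, below my ceiling. The neighbour is Wednesday's recipe with 0.52 M of D, so 0.375 equiv of X. There X is the limiting reagent, with 1.81% of its charge left at 10.0 h. At that level, c(X) = 0.003533 M, the lifetime is 284 h, and 10 h over it is 0.0353. That neighbour holds J 2.02 × 10⁻⁴ M, and its share of L in L plus E is 99.6%.

(All runs were generated by integration with constants of no real substance, and the scatter is random.)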